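## The problem

β-Collatolic acid (29) is an achiral diaryl ether. Ring A is a benzoic acid with C1' bearing the carboxyl group, C2' a 2-oxoheptyl chain, C3' the ether oxygen, C4' and C6' free phenols, and hydrogen only at C5'. The ether oxygen leads to C8 of a 6-methoxy-3-pentylisochromen-1-one, whose benzene ring is ring B (C4a, C5, C6, C7, C8, C8a) and whose pyranone is ring C (C1, O2, C3, C4). There is no stereocentre and no stereogenic double bond, so the difficulty is purely regiochemical: five substituents in fixed order on ring A, one methyl ether (O6) to be told apart from two phenols (O4', O6'), and an ether oxygen flanked by the C2' and C4' substituents on one side and by the lactone carbonyl at C8a on the other. Both aryl partners of that ether are electron-rich and ortho-substituted, which is where Ullmann and SNAr couplings are weakest. The functional groups are sensitive: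
- the 2-(2-oxoalkyl)benzoic acid of ring A can cyclodehydrate to a second isocoumarin in strong acid;
- its benzylic CH2 is easily enolised;
- the 2,4-dihydroxybenzoic acid decarboxylates when heated as the free acid;
- the ring C lactone opens with hydroxide or alkoxide, and its C3=C4 bond can be hydrogenated.

What the structure offers is ring B. Its oxygens at C6 and C8 are meta, as in a cyclohexane-1,3-dione, while C8a carries a carboxyl carbon (C1) and C4a a two-carbon unit (C4, C3) at the oxidation level of an alkyne; ring B is therefore the sum of a 1,3-dioxygenated cyclohexadiene and a 2-alkynoate, and the crowded C8–O bond can be made as a vinylogous ester before ring B is aromatic.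

## Retrosynthesis

**29 to 28 to 27 (unmasking).** The last two operations only unmask. The three benzyl–oxygen bonds of 28 (one ester, two ethers) are cut last because hydrogenolysis is neutral, so the ring A keto acid appears without acid or base present. The ketone is released one step earlier from dioxolane 27, while the carboxyl group is still an ester and cannot lactonise. The forward reaction must stop before the C3=C4 bond of ring C is reduced.

**27 to 26 (ring C).** Ring C is opened at O2–C3: the lactone becomes a methyl ester on C8a, and C3–C4 becomes a triple bond (a hept-1-ynyl group on C4a) in 26. The neighbouring cut, cyclodehydration of a second keto acid, would give ring B and ring A the same 2-oxoheptyl benzoate unit. This cut instead keeps the two units in different disguises (alkyne on ring B, dioxolane on ring A), so each can be addressed alone. The forward step must deliver the ester oxygen to the alkyne carbon remote from the ring (6-endo) and give up the O-methyl group.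

**26 to 24 (O6).** The O6–CH3 bond is cut, leaving aryl silyl ether 24. The silyl group is what distinguishes O6 from the other phenolic oxygens, all of which are benzylated or part of the ether. The exchange passes through phenoxide 25 and only requires that the benzyl groups and esters stay.

**24 to 22 and 17 (key disconnection, ring B).** Ring B of 24 is cut at C8–C8a and C5–C4a, with a saturated two-carbon bridge put back across C5 and C8. This gives bicyclic adduct 23 and, from it, diene 22 and diynoate 17. The cut is preferred to the diaryl ether C8–O bond (hindered and electron-rich on both sides) and to a polyketide-type closure of ring B (several folding modes). It removes a tetrasubstituted arene in one step and leaves a cyclohexenone derivative and a linear C10 ester. The forward reaction must bond the silyl enol ether terminus of 22 to the β-carbon of 17, react only at the ester-bearing triple bond, and outrun hydrogen shifts in the diene.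

**22 to 20 to 11 and 19 (the ether oxygen).** Diene 22 is the silyl dienol ether of 3-aryloxycyclohexenone 20, reached through dienolate 21. Cutting the vinylic C–O bond of 20 gives phenol 11 and chloro enone 19, which comes from dione 18. The crowded ether bond is thus formed by addition–elimination at an unhindered sp2 carbon of a small ring, not at an arene. Enolisation of 20 must occur at the α' methylene and not at the γ position, because only the former gives the 1-aryloxy-3-silyloxy diene.

**17 to 16 to 15 to 13 and 14 (the diynoate).** The sp–sp bond C3–C4 of 17 (the future C4a–C4 bond) is cut. Bromoalkyne 13, from heptyne 12, is coupled with propargylic alcohol 14 and not with a propiolate ester, because the amine that the copper coupling needs would add to a propiolate. Diynol 15 is then oxidised to acid 16 and esterified.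

**11 back to 1 (ring A).** The C3'–O bond of 11 is traced back to a C–B bond (10) and a C–Br bond (9). Dioxolane 9 comes from ketone 8. Ketone 8 is cut at the CH2–C(=O) bond into the benzylic anion 6 of bromo toluate 3 and Weinreb amide 5 (from acid chloride 4), joined through adduct 7. Toluate 3 comes from orsellinic acid 1 through its tribenzyl derivative 2. Compound 1 already has C1', the C2' carbon and the C4' and C6' oxygens; only O3' and six chain carbons are missing. The bromine serves twice: it marks C3' for the oxygen and acidifies the neighbouring methyl group. Bromination must choose C3' (para to one benzyloxy group, ortho to the other) over C5', which lies between the two benzyloxy groups.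

## Roads not taken

**Alternative 1: ring A by vinylketene benzannulation.** The cut goes through ring A at C3'–C4', C5'–C6' and C6'–C1'. It leaves a vinylketene that already carries the finished isocoumarin as its aryloxy substituent, and the two-carbon partner (triisopropylsilyloxy)ethyne A2. In the forward sense a tertiary amine would turn an α-aryloxy acid chloride into the ketene. [2+2] addition to A2, four-electron opening of the cyclobutenone and six-electron closure would then give phenol A1, with O4' silylated and O6' free.

- Merits: all six positions of ring A are fixed in one step, the two phenols come out differentiated, and no halogenation–borylation sequence is needed. Because the isocoumarin is complete, there is no late alkyne cyclisation and no hydrogenolysis next to C3=C4. In these respects A1 is the better intermediate.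
- Weak points: the hindered ether bond still has to be made, now by alkylating an 8-hydroxyisocoumarin whose phenol is hydrogen-bonded to the lactone carbonyl. Ketenes with an oxygen substituent on the ketene carbon dimerise readily and are not the usual partners in this benzannulation. The acid chloride must coexist with a tert-butyl ester and a dioxolane. The final release of the tert-butyl ester needs the kind of strong acid in which the ring A keto acid dehydrates. The most valuable fragment also sits at the start of a long linear sequence.
- Against this the chosen plan sets routine aromatic chemistry on cheap 1, a key step (22 with 17) with closer precedent, and a neutral last step.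

**Alternative 2: ring A as a cyclohexanedione, aromatised late.** Ring A is cut at C1'–C2' and C5'–C6' and taken down one oxidation level. Dibenzyl malonate A4 would add in Michael fashion to an acyclic α-aryloxy enone (aryl again being the finished isocoumarin). The methyl ketone enolate would then attack one malonate ester in a Dieckmann-type closure, giving dione A3. A dehydrogenation would later make the resorcinol.

- Merits: this is the classical and cheapest way to alkylresorcylates, with precedent for the ring formation at least as strong as for the chosen key step, and only base is needed.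
- Weak points: the enone is β-substituted and α-oxygenated, so it is a poor acceptor and the addition is reversible. The three stereocentres of A3 serve no purpose. The aromatisation needs a halogen or quinone oxidant in the presence of an electron-rich isocoumarin (C5 and C7 are open to attack) and a benzylic ketal. The crowded ether must again be made first, on the hydrogen-bonded 8-hydroxyisocoumarin.
- Against the cheaper reagents and stronger precedent the chosen plan sets a redox-neutral aromatisation (23 to 24 by cycloreversion), no oxidant near the finished rings, and substituent positions fixed by one cycloaddition.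

**Alternative 3: ring B by pyrone opening and aldol reclosure.** The same ring is made as in the chosen plan but cut at C8a–C4a and at C1–O2, leaving pyrone A6. A magnesium alkoxide in its parent alcohol would open the pyrone at the lactone carbonyl. C8a would add to the C4a ketone by aldol condensation to close ring B, and the C3 enol would lactonise onto the C1 ester to give 6-hydroxyisocoumarin A5. One O-methylation of A5 would give 27.

- Merits: rings B and C form together at low temperature, and the sequence after the key step is shorter than in the chosen plan by one step. If opening and folding were selective, this road would be the shorter one.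
- Weak points: the 4-aryloxy-2-pyrone is a vinylogous carbonate, and alkoxide can attack C4 and expel the ring A phenoxide, which destroys the ether. The polycarbonyl chain has several aldol and Claisen folding modes. Making A6 means acylating a pyrone side chain in the presence of the ring A benzyl ester.
- Against the shorter endgame the chosen plan sets a cycloaddition that allows only one connectivity, an aryloxy group that sits on a bridgehead in 23 and cannot leave, and known behaviour of alkoxy-silyloxy cyclohexadienes toward alkynoates.

Key step: step 15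

Remark: 29 is taken as the open keto acid drawn; a ring–chain equilibrium of the ring A keto acid with its lactol would not change the route.

## Steps

Step 1
Reactants: 1 orsellinic acid (2,4-dihydroxy-6-methylbenzoic acid)
Product: 2 benzyl 2,4-bis(benzyloxy)-6-methylbenzoate
Conditions: BnBr (3.5 equiv), K2CO3, DMF, rt then 60 °C
Reagents that add atoms: benzyl bromide, BrCc1ccccc1
Why: Williamson-type O-alkylation; the carboxylate is benzylated first at room temperature, which removes the risk of decarboxylation, then the 4-OH and, on warming, the hydrogen-bonded 2-OH, as is routine for 2,4-dihydroxybenzoic acids.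

Step 2
Reactants: 2 benzyl 2,4-bis(benzyloxy)-6-methylbenzoate
Product: 3 benzyl 4,6-bis(benzyloxy)-3-bromo-2-methylbenzoate
Conditions: NBS, MeCN, 0 °C to rt, dark
Reagents that add atoms: N-bromosuccinimide, O=C1CCC(=O)N1Br
Why: Electrophilic aromatic bromination; the carbon that becomes C3 (para to one benzyloxy group, ortho to the other) is attacked in preference to the carbon between the two benzyloxy groups, the usual preference of 1,3-dialkoxybenzenes and orcinol ethers, and a polar solvent in the dark suppresses radical bromination of the methyl group.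

Step 3
Reactants: 4 hexanoyl chloride
Product: 5 N-methoxy-N-methylhexanamide
Conditions: MeNHOMe·HCl, Et3N (2.2 equiv), CH2Cl2, 0 °C to rt
Reagents that add atoms: N,O-dimethylhydroxylamine hydrochloride, CNOC.Cl
Why: Acylation of an amine hydrochloride by an acid chloride in the presence of a tertiary amine, the standard preparation of a Weinreb amide.

Step 4
Reactants: 3 benzyl 4,6-bis(benzyloxy)-3-bromo-2-methylbenzoate; 5 N-methoxy-N-methylhexanamide
Product: 8 benzyl 4,6-bis(benzyloxy)-3-bromo-2-(2-oxoheptyl)benzoate, via benzylic lithium species 6 (not isolated), via lithium hemiaminal alkoxide 7 (not isolated)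
Conditions: LiN(iPr)2 (1.2 equiv), THF, −78 °C; then 5, −78 to −40 °C; aq NH4Cl
Reagents that add atoms: none
Why: Lateral lithiation of an o-toluate and acylation with a Weinreb amide, as used for resorcylic acid lactones including toluates with an ortho halogen; the ring methyl group is the most acidic site (vinylogous to the ester and next to bromine), LiN(iPr)2 does not exchange the aryl bromide, and the chelated adduct 7 holds the ketone back until the quench, so neither over-addition nor lactonisation of a ketone enolate onto the ester should occur.

Step 5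
Reactants: 8 benzyl 4,6-bis(benzyloxy)-3-bromo-2-(2-oxoheptyl)benzoate
Product: 9 benzyl 4,6-bis(benzyloxy)-3-bromo-2-[(2-pentyl-1,3-dioxolan-2-yl)methyl]benzoate
Conditions: (TMSOCH2)2, TMSOTf (5 mol %), CH2Cl2, −78 to −20 °C; pyridine quench
Reagents that add atoms: 1,2-bis(trimethylsilyloxy)ethane, C[Si](C)(C)OCCO[Si](C)(C)C
Why: Noyori ketalisation under aprotic conditions at low temperature; it masks the enolisable benzylic ketone without the hot protic acid that could close the keto ester to an isocoumarin, and benzyl ethers, ester and aryl bromide are inert to catalytic TMSOTf.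

Step 6
Reactants: 9 benzyl 4,6-bis(benzyloxy)-3-bromo-2-[(2-pentyl-1,3-dioxolan-2-yl)methyl]benzoate
Product: 10 benzyl 4,6-bis(benzyloxy)-2-[(2-pentyl-1,3-dioxolan-2-yl)methyl]-3-(4,4,5,5-tetramethyl-1,3,2-dioxaborolan-2-yl)benzoate
Conditions: B2pin2, Pd(OAc)2 (5 mol %), SPhos (10 mol %), KOAc, 1,4-dioxane, 90 °C
Reagents that add atoms: bis(pinacolato)diboron, CC1(C)OB(OC1(C)C)B1OC(C)(C)C(C)(C)O1
Why: Miyaura borylation; the bulky, electron-rich biaryl phosphine is chosen because the bromide has two ortho substituents, and KOAc is too weak a base to attack the esters or to promote Suzuki coupling of the product.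

Step 7
Reactants: 10 benzyl 4,6-bis(benzyloxy)-2-[(2-pentyl-1,3-dioxolan-2-yl)methyl]-3-(4,4,5,5-tetramethyl-1,3,2-dioxaborolan-2-yl)benzoate
Product: 11 benzyl 4,6-bis(benzyloxy)-3-hydroxy-2-[(2-pentyl-1,3-dioxolan-2-yl)methyl]benzoate
Conditions: H2O2 (30% aq), NaOH (1 M aq), THF, 0 °C
Reagents that add atoms: hydrogen peroxide, OO
Why: Oxidation of an arylboronate with basic hydrogen peroxide (1,2-shift of the aryl group from boron to oxygen, then hydrolysis); the 2,6-disubstituted benzyl ester should resist cold dilute hydroxide over the short reaction time.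

Step 8
Reactants: 12 hept-1-yne
Product: 13 1-bromohept-1-yne
Conditions: NBS, AgNO3 (10 mol %), acetone, rt
Reagents that add atoms: N-bromosuccinimide, O=C1CCC(=O)N1Br
Why: Silver-catalysed electrophilic bromination of a terminal alkyne, the standard route to 1-bromoalkynes.

Step 9
Reactants: 13 1-bromohept-1-yne; 14 prop-2-yn-1-ol
Product: 15 deca-2,4-diyn-1-ol
Conditions: CuCl (5 mol %), NH2OH·HCl, n-BuNH2 (30% aq), Et2O, 0 °C to rt
Reagents that add atoms: none
Why: Cadiot–Chodkiewicz coupling; the copper acetylide of 14 reacts with the bromoalkyne to give the unsymmetrical diyne while hydroxylamine keeps copper monovalent, and the free alcohol is tolerated and avoids the amine addition a propiolate ester would suffer.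

Step 10
Reactants: 15 deca-2,4-diyn-1-ol
Product: 16 deca-2,4-diynoic acid
Conditions: CrO3, H2SO4 (aq), acetone, 0 °C (Jones oxidation)
Reagents that add atoms: water, O
Why: Jones oxidation of a primary propargylic alcohol to the acid through the aldehyde hydrate; conjugated diynes withstand the cold acidic chromium reagent, and this is the classical access to 2,4-diynoic acids.

Step 11
Reactants: 16 deca-2,4-diynoic acid
Product: 17 methyl deca-2,4-diynoate
Conditions: MeI, KHCO3, DMF, rt
Reagents that add atoms: iodomethane, CI
Why: O-Alkylation of the carboxylate under a weak base at room temperature, which avoids the alkyne–allene isomerisation and the decarboxylation that stronger base or heat could cause.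

Step 12
Reactants: 18 cyclohexane-1,3-dione
Product: 19 3-chlorocyclohex-2-en-1-one
Conditions: (COCl)2, DMF (cat.), CH2Cl2, 0 °C to rt
Reagents that add atoms: oxalyl chloride, O=C(Cl)C(Cl)=O
Why: Conversion of a 1,3-dione into its vinylogous acid chloride by Vilsmeier-type activation of the enol, a standard preparation of this β-chloro enone.

Step 13
Reactants: 11 benzyl 4,6-bis(benzyloxy)-3-hydroxy-2-[(2-pentyl-1,3-dioxolan-2-yl)methyl]benzoate; 19 3-chlorocyclohex-2-en-1-one
Product: 20 benzyl 4,6-bis(benzyloxy)-3-[(3-oxocyclohex-1-en-1-yl)oxy]-2-[(2-pentyl-1,3-dioxolan-2-yl)methyl]benzoate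
Conditions: Cs2CO3, DMF, 50 °C
Reagents that add atoms: none
Why: Addition–elimination (vinylic nucleophilic substitution) of the phenoxide at the β-carbon of the chloro enone, a known reaction of 3-chlorocyclohexenone with phenols; attack of a hindered phenoxide on an unhindered sp2 carbon is far less demanding than an arylation.

Step 14
Reactants: 20 benzyl 4,6-bis(benzyloxy)-3-[(3-oxocyclohex-1-en-1-yl)oxy]-2-[(2-pentyl-1,3-dioxolan-2-yl)methyl]benzoate
Product: 22 benzyl 4,6-bis(benzyloxy)-2-[(2-pentyl-1,3-dioxolan-2-yl)methyl]-3-{[3-(trimethylsilyloxy)cyclohexa-1,3-dien-1-yl]oxy}benzoate, via lithium dienolate 21 (not isolated)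
Conditions: LiN(iPr)2 (1.1 equiv), THF, −78 °C; then TMSCl, −78 °C to rt; pentane, filtration under argon
Reagents that add atoms: chlorotrimethylsilane, C[Si](C)(C)Cl
Why: Kinetic deprotonation of a vinylogous ester takes place at the α' methylene (Stork–Danheiser regiochemistry), and O-silylation of dienolate 21 gives the 1-aryloxy-3-silyloxy diene just as the known 1-alkoxy analogues are made; at −78 °C the ketone α'-protons should be removed much faster than the ring A benzylic or benzyl ester protons.

Step 15
Reactants: 22 benzyl 4,6-bis(benzyloxy)-2-[(2-pentyl-1,3-dioxolan-2-yl)methyl]-3-{[3-(trimethylsilyloxy)cyclohexa-1,3-dien-1-yl]oxy}benzoate; 17 methyl deca-2,4-diynoate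
Product: 24 benzyl 4,6-bis(benzyloxy)-3-[3-(hept-1-yn-1-yl)-2-(methoxycarbonyl)-5-(trimethylsilyloxy)phenoxy]-2-[(2-pentyl-1,3-dioxolan-2-yl)methyl]benzoate, via bicyclo[2.2.2]octadiene adduct 23 (not isolated)
Conditions: 17 (1.5 equiv), BHT (cat.), o-xylene, sealed tube, 110 °C then 165 °C
Reagents that add atoms: none
Why: Alder–Rickert sequence: a normal-demand [4+2] cycloaddition between the electron-rich, s-cis-locked diene 22 and the ester-bearing triple bond of 17 gives the bicyclo[2.2.2]octa-2,5-diene 23, which on further heating undergoes [4+2] cycloreversion with loss of its saturated two-carbon bridge as ethylene to give benzoate 24. The closest known reaction type is the same sequence between 1-alkoxy-3-silyloxycyclohexa-1,3-dienes and alkynoates, which gives resorcinol monoethers; here an aryloxy group stands in for the alkoxy group. Ring B is closed by intermolecular cycloaddition, both σ bonds (C8–C8a and C5–C4a) forming suprafacially in one step, and becomes aromatic by cycloreversion, so no chain cyclisation mode is involved. No stereocentre is set, since the two bridgehead centres of racemic 23 disappear on aromatisation. The regioselectivity needed (ester ortho to the aryloxy group) follows from the diene, where both oxygen donors place the largest HOMO coefficient on the unsubstituted silyl enol ether terminus, and from the ynoate, whose β-carbon has the largest LUMO coefficient; these two carbons join (C5–C4a) and the aryloxy-bearing terminus bonds to the α-carbon (C8–C8a). The site selectivity needed (C2≡C3 of 17 over C4≡C5) rests on the direct conjugation of C2≡C3 with the ester, and the triple bond left in 24 is an unactivated, ortho-flanked aryl alkyne that should not add a second diene. In 23 the aryloxy group sits on a bridgehead and cannot be eliminated, so loss of ethylene is the only path to the arene. An excess of 17 and a first stage at 110 °C are meant to let the cycloaddition outrun the 1,5-hydrogen shift of the diene before the temperature is raised for the cycloreversion.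

Step 16
Reactants: 24 benzyl 4,6-bis(benzyloxy)-3-[3-(hept-1-yn-1-yl)-2-(methoxycarbonyl)-5-(trimethylsilyloxy)phenoxy]-2-[(2-pentyl-1,3-dioxolan-2-yl)methyl]benzoate
Product: 26 benzyl 4,6-bis(benzyloxy)-3-[3-(hept-1-yn-1-yl)-5-methoxy-2-(methoxycarbonyl)phenoxy]-2-[(2-pentyl-1,3-dioxolan-2-yl)methyl]benzoate, via cesium phenoxide 25 (not isolated)
Conditions: CsF, MeI, DMF, rt
Reagents that add atoms: iodomethane, CI
Why: Fluoride cleaves the aryl silyl ether to phenoxide 25, which is methylated in the same flask (Williamson ether synthesis); benzyl ethers, both esters, the alkyne and the dioxolane are inert, and any phenol formed by adventitious desilylation of 24 should converge to 26 under the same conditions.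

Step 17
Reactants: 26 benzyl 4,6-bis(benzyloxy)-3-[3-(hept-1-yn-1-yl)-5-methoxy-2-(methoxycarbonyl)phenoxy]-2-[(2-pentyl-1,3-dioxolan-2-yl)methyl]benzoate
Product: 27 benzyl 4,6-bis(benzyloxy)-3-[(6-methoxy-1-oxo-3-pentyl-1H-isochromen-8-yl)oxy]-2-[(2-pentyl-1,3-dioxolan-2-yl)methyl]benzoate
Conditions: AgOTf (10 mol %), TsOH·H2O (20 mol %), H2O (2 equiv), ClCH2CH2Cl, 60 °C
Reagents that add atoms: none
Why: π-Acid-catalysed 6-endo-dig cyclisation of a methyl 2-alkynylbenzoate, a known route to 3-alkylisocoumarins: the ester carbonyl oxygen adds to the silver-activated alkyne at the carbon remote from the ring, water takes over the O-methyl group and protodemetalation sets C4–H. Only the ring B ester has an alkyne within reach, and if the dioxolane is partly lost under the mildly acidic conditions the material converges in step 18.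

Step 18
Reactants: 27 benzyl 4,6-bis(benzyloxy)-3-[(6-methoxy-1-oxo-3-pentyl-1H-isochromen-8-yl)oxy]-2-[(2-pentyl-1,3-dioxolan-2-yl)methyl]benzoate
Product: 28 benzyl 4,6-bis(benzyloxy)-3-[(6-methoxy-1-oxo-3-pentyl-1H-isochromen-8-yl)oxy]-2-(2-oxoheptyl)benzoate
Conditions: HCl (1 M aq), THF, rt
Reagents that add atoms: water, O
Why: Acid-catalysed ketal hydrolysis, done while the carboxyl group is still a benzyl ester so that the liberated ketone has no free acid to lactonise with; the isocoumarin lactone is stable to dilute aqueous acid.

Step 19
Reactants: 28 benzyl 4,6-bis(benzyloxy)-3-[(6-methoxy-1-oxo-3-pentyl-1H-isochromen-8-yl)oxy]-2-(2-oxoheptyl)benzoate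
Product: 29 4,6-dihydroxy-3-[(6-methoxy-1-oxo-3-pentyl-1H-isochromen-8-yl)oxy]-2-(2-oxoheptyl)benzoic acid (β-collatolic acid)
Conditions: H2 (1 atm), 10% Pd/C, EtOAc, rt
Reagents that add atoms: none
Why: Hydrogenolysis of the benzyl ester and the two aryl benzyl ethers over palladium under neutral conditions should release the acid and both phenols in one operation; benzylic C–O bonds are cleaved faster than the trisubstituted, conjugated C3=C4 bond of the isocoumarin is reduced, so the reaction is to be stopped after uptake of three equivalents of hydrogen.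

## Compound list

1 | orsellinic acid (2,4-dihydroxy-6-methylbenzoic acid) | Cc1cc(O)cc(O)c1C(=O)O | starting material
2 | benzyl 2,4-bis(benzyloxy)-6-methylbenzoate | Cc1cc(OCc2ccccc2)cc(OCc2ccccc2)c1C(=O)OCc1ccccc1 | intermediate
3 | benzyl 4,6-bis(benzyloxy)-3-bromo-2-methylbenzoate | Cc1c(Br)c(OCc2ccccc2)cc(OCc2ccccc2)c1C(=O)OCc1ccccc1 | intermediate
4 | hexanoyl chloride | CCCCCC(=O)Cl | starting material
5 | N-methoxy-N-methylhexanamide | CCCCCC(=O)N(C)OC | intermediate
6 | benzyl 4,6-bis(benzyloxy)-3-bromo-2-(lithiomethyl)benzoate (benzylic lithium species, not isolated) | [Li]Cc1c(Br)c(OCc2ccccc2)cc(OCc2ccccc2)c1C(=O)OCc1ccccc1 | intermediate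
7 | lithium 1-{3,5-bis(benzyloxy)-2-[(benzyloxy)carbonyl]-6-bromophenyl}-2-[methoxy(methyl)amino]heptan-2-olate (racemic hemiaminal alkoxide, not isolated) | CCCCCC(O[Li])(Cc1c(Br)c(OCc2ccccc2)cc(OCc2ccccc2)c1C(=O)OCc1ccccc1)N(C)OC | intermediate
8 | benzyl 4,6-bis(benzyloxy)-3-bromo-2-(2-oxoheptyl)benzoate | CCCCCC(=O)Cc1c(Br)c(OCc2ccccc2)cc(OCc2ccccc2)c1C(=O)OCc1ccccc1 | intermediate
9 | benzyl 4,6-bis(benzyloxy)-3-bromo-2-[(2-pentyl-1,3-dioxolan-2-yl)methyl]benzoate | CCCCCC1(Cc2c(Br)c(OCc3ccccc3)cc(OCc3ccccc3)c2C(=O)OCc2ccccc2)OCCO1 | intermediate
10 | benzyl 4,6-bis(benzyloxy)-2-[(2-pentyl-1,3-dioxolan-2-yl)methyl]-3-(4,4,5,5-tetramethyl-1,3,2-dioxaborolan-2-yl)benzoate | CCCCCC1(Cc2c(B3OC(C)(C)C(C)(C)O3)c(OCc3ccccc3)cc(OCc3ccccc3)c2C(=O)OCc2ccccc2)OCCO1 | intermediate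
11 | benzyl 4,6-bis(benzyloxy)-3-hydroxy-2-[(2-pentyl-1,3-dioxolan-2-yl)methyl]benzoate | CCCCCC1(Cc2c(O)c(OCc3ccccc3)cc(OCc3ccccc3)c2C(=O)OCc2ccccc2)OCCO1 | intermediate
12 | hept-1-yne | CCCCCC#C | starting material
13 | 1-bromohept-1-yne | CCCCCC#CBr | intermediate
14 | prop-2-yn-1-ol | C#CCO | starting material
15 | deca-2,4-diyn-1-ol | CCCCCC#CC#CCO | intermediate
16 | deca-2,4-diynoic acid | CCCCCC#CC#CC(=O)O | intermediate
17 | methyl deca-2,4-diynoate | CCCCCC#CC#CC(=O)OC | intermediate
18 | cyclohexane-1,3-dione | O=C1CCCC(=O)C1 | starting material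
19 | 3-chlorocyclohex-2-en-1-one | O=C1C=C(Cl)CCC1 | intermediate
20 | benzyl 4,6-bis(benzyloxy)-3-[(3-oxocyclohex-1-en-1-yl)oxy]-2-[(2-pentyl-1,3-dioxolan-2-yl)methyl]benzoate | O=C1C=C(Oc2c(CC3(CCCCC)OCCO3)c(C(=O)OCc3ccccc3)c(OCc3ccccc3)cc2OCc2ccccc2)CCC1 | intermediate
21 | lithium 5-aryloxycyclohexa-1,5-dien-1-olate, aryl = ring A of 20 (lithium dienolate, not isolated) | [Li]OC1=CCCC(Oc2c(CC3(CCCCC)OCCO3)c(C(=O)OCc3ccccc3)c(OCc3ccccc3)cc2OCc2ccccc2)=C1 | intermediate
22 | benzyl 4,6-bis(benzyloxy)-2-[(2-pentyl-1,3-dioxolan-2-yl)methyl]-3-{[3-(trimethylsilyloxy)cyclohexa-1,3-dien-1-yl]oxy}benzoate | C[Si](C)(C)OC1=CCCC(Oc2c(CC3(CCCCC)OCCO3)c(C(=O)OCc3ccccc3)c(OCc3ccccc3)cc2OCc2ccccc2)=C1 | intermediate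
23 | methyl 1-aryloxy-3-(hept-1-yn-1-yl)-5-(trimethylsilyloxy)bicyclo[2.2.2]octa-2,5-diene-2-carboxylate, aryl = ring A of 20 (racemic adduct, not isolated) | COC(=O)C1=C(C#CCCCCC)C2CCC1(Oc3c(CC4(CCCCC)OCCO4)c(C(=O)OCc4ccccc4)c(OCc4ccccc4)cc3OCc3ccccc3)C=C2O[Si](C)(C)C | intermediate
24 | benzyl 4,6-bis(benzyloxy)-3-[3-(hept-1-yn-1-yl)-2-(methoxycarbonyl)-5-(trimethylsilyloxy)phenoxy]-2-[(2-pentyl-1,3-dioxolan-2-yl)methyl]benzoate | CCCCCC#Cc1cc(O[Si](C)(C)C)cc(Oc2c(CC3(CCCCC)OCCO3)c(C(=O)OCc3ccccc3)c(OCc3ccccc3)cc2OCc2ccccc2)c1C(=O)OC | intermediate
25 | cesium 3-aryloxy-5-(hept-1-yn-1-yl)-4-(methoxycarbonyl)phenolate, aryl = ring A of 20 (not isolated) | CCCCCC#Cc1cc([O-])cc(Oc2c(CC3(CCCCC)OCCO3)c(C(=O)OCc3ccccc3)c(OCc3ccccc3)cc2OCc2ccccc2)c1C(=O)OC.[Cs+] | intermediate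
26 | benzyl 4,6-bis(benzyloxy)-3-[3-(hept-1-yn-1-yl)-5-methoxy-2-(methoxycarbonyl)phenoxy]-2-[(2-pentyl-1,3-dioxolan-2-yl)methyl]benzoate | CCCCCC#Cc1cc(OC)cc(Oc2c(CC3(CCCCC)OCCO3)c(C(=O)OCc3ccccc3)c(OCc3ccccc3)cc2OCc2ccccc2)c1C(=O)OC | intermediate
27 | benzyl 4,6-bis(benzyloxy)-3-[(6-methoxy-1-oxo-3-pentyl-1H-isochromen-8-yl)oxy]-2-[(2-pentyl-1,3-dioxolan-2-yl)methyl]benzoate | CCCCCc1cc2cc(OC)cc(Oc3c(CC4(CCCCC)OCCO4)c(C(=O)OCc4ccccc4)c(OCc4ccccc4)cc3OCc3ccccc3)c2c(=O)o1 | intermediate
28 | benzyl 4,6-bis(benzyloxy)-3-[(6-methoxy-1-oxo-3-pentyl-1H-isochromen-8-yl)oxy]-2-(2-oxoheptyl)benzoate | CCCCCC(=O)Cc1c(Oc2cc(OC)cc3cc(CCCCC)oc(=O)c23)c(OCc2ccccc2)cc(OCc2ccccc2)c1C(=O)OCc1ccccc1 | intermediate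
29 | 4,6-dihydroxy-3-[(6-methoxy-1-oxo-3-pentyl-1H-isochromen-8-yl)oxy]-2-(2-oxoheptyl)benzoic acid (β-collatolic acid, achiral) | CCCCCC(=O)Cc1c(Oc2cc(OC)cc3cc(CCCCC)oc(=O)c23)c(O)cc(O)c1C(=O)O | target

## Step count and risks

Total: 19 steps. Longest linear sequence: 13 steps from orsellinic acid 1 (steps 1, 2, 4, 5, 6, 7, 13, 14, 15, 16, 17, 18, 19). Side branches: step 3 (amide 5), steps 8 to 11 (diynoate 17) and step 12 (chloro enone 19).

Least certain steps:

**Step 15 (key step).** The β-substituted ynoate is a slower dienophile than a propiolate, and the aryloxy-bearing diene terminus is crowded. The cycloaddition may therefore be outrun by the thermal 1,5-hydrogen shift of the diene, by desilylation back to 20, or by oligomerisation of the diynoate at the temperature needed for ethylene loss. Partial addition at the distal triple bond is a lesser risk. Fallback, setting out from 22: methyl prop-2-ynoate is brominated (NBS, AgNO3) to methyl 3-bromoprop-2-ynoate F1, a smaller and more reactive dienophile with the same polarisation. With 22 it should give, through the bicyclic bromo adduct F2 and loss of ethylene, the aryl bromide silyl ether F3. Exchange of silyl for methyl (CsF, MeI) gives the bromo methyl ether F4. Sonogashira coupling of F4 with hept-1-yne 12 (Pd(PPh3)2Cl2, CuI, Et3N) installs the alkyne and returns to the route at 26.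

**Step 13.** The phenoxide of 11 has two ortho substituents, so the substitution may be slow, and chloro enone 19 may meanwhile be hydrolysed back to 18 by traces of water. Fallback, setting out from 11 and 18: dione 18 is converted with PPh3, I2 and Et3N into 3-iodocyclohex-2-en-1-one F5. Copper-catalysed C–O coupling of F5 with 11 (CuI, N,N-dimethylglycine, Cs2CO3, 1,4-dioxane, 90 °C), an Ullmann-type vinylation of a phenol, returns to the route at 20.

**Step 17.** The methyl ester has two ortho substituents and is twisted out of the ring plane. Closure may therefore be sluggish, may partly take the 5-exo course, or may be accompanied by acid-promoted loss of the dioxolane before the ring closes. Fallback, setting out from 26: electrophilic iodocyclisation (I2, MeCN, rt), which does not depend on a catalytic π-acid and is 6-endo selective for such esters, gives the 4-iodoisocoumarin F6. Reductive removal of iodine (Pd(OAc)2, PPh3, HCO2H, Et3N, DMF) returns to the route at 27.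

**Step 19.** Hydrogenolysis of the more hindered benzyl ether may be slow enough for competing saturation of the C3=C4 bond of ring C. Fallback, setting out from 28: Lewis-acid debenzylation with BCl3 and pentamethylbenzene as benzyl cation scavenger (CH2Cl2, −78 °C) cleaves the benzyl ester and both ethers without a reductant. The enol lactone double bond is then not at risk and the 6-methoxy group, which has no neighbouring carbonyl, should be spared. This fallback makes no new compound and arrives directly at 29.

## Further compounds

F1 | step 15 | methyl 3-bromoprop-2-ynoate | COC(=O)C#CBr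
F2 | step 15 | methyl 1-aryloxy-3-bromo-5-(trimethylsilyloxy)bicyclo[2.2.2]octa-2,5-diene-2-carboxylate, aryl = ring A of 20 (racemic, not isolated) | COC(=O)C1=C(Br)C2CCC1(Oc3c(CC4(CCCCC)OCCO4)c(C(=O)OCc4ccccc4)c(OCc4ccccc4)cc3OCc3ccccc3)C=C2O[Si](C)(C)C
F3 | step 15 | benzyl 4,6-bis(benzyloxy)-3-[3-bromo-2-(methoxycarbonyl)-5-(trimethylsilyloxy)phenoxy]-2-[(2-pentyl-1,3-dioxolan-2-yl)methyl]benzoate | COC(=O)c1c(Br)cc(O[Si](C)(C)C)cc1Oc1c(CC2(CCCCC)OCCO2)c(C(=O)OCc2ccccc2)c(OCc2ccccc2)cc1OCc1ccccc1
F4 | step 15 | benzyl 4,6-bis(benzyloxy)-3-[3-bromo-5-methoxy-2-(methoxycarbonyl)phenoxy]-2-[(2-pentyl-1,3-dioxolan-2-yl)methyl]benzoate | COC(=O)c1c(Br)cc(OC)cc1Oc1c(CC2(CCCCC)OCCO2)c(C(=O)OCc2ccccc2)c(OCc2ccccc2)cc1OCc1ccccc1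
F5 | step 13 | 3-iodocyclohex-2-en-1-one | O=C1C=C(I)CCC1
F6 | step 17 | benzyl 4,6-bis(benzyloxy)-3-[(4-iodo-6-methoxy-1-oxo-3-pentyl-1H-isochromen-8-yl)oxy]-2-[(2-pentyl-1,3-dioxolan-2-yl)methyl]benzoate | CCCCCc1oc(=O)c2c(Oc3c(CC4(CCCCC)OCCO4)c(C(=O)OCc4ccccc4)c(OCc4ccccc4)cc3OCc3ccccc3)cc(OC)cc2c1I
F0 | step 19 | none | none
A1 | alternative 1 | tert-butyl 6-hydroxy-3-[(6-methoxy-1-oxo-3-pentyl-1H-isochromen-8-yl)oxy]-2-[(2-pentyl-1,3-dioxolan-2-yl)methyl]-4-(triisopropylsilyloxy)benzoate | CCCCCC1(Cc2c(Oc3cc(OC)cc4cc(CCCCC)oc(=O)c34)c(O[Si](C(C)C)(C(C)C)C(C)C)cc(O)c2C(=O)OC(C)(C)C)OCCO1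
A2 | alternative 1 | (triisopropylsilyloxy)ethyne | C#CO[Si](C(C)C)(C(C)C)C(C)C
A3 | alternative 2 | benzyl 3-[(6-methoxy-1-oxo-3-pentyl-1H-isochromen-8-yl)oxy]-4,6-dioxo-2-[(2-pentyl-1,3-dioxolan-2-yl)methyl]cyclohexane-1-carboxylate (racemic, substituents at C1, C2 and C3 mutually trans) | [C@H]1(C(=O)OCc2ccccc2)C(=O)CC(=O)[C@@H](Oc2cc(OC)cc3cc(CCCCC)oc(=O)c23)[C@@H]1CC1(CCCCC)OCCO1
A4 | alternative 2 | dibenzyl malonate | O=C(CC(=O)OCc1ccccc1)OCc1ccccc1
A5 | alternative 3 | benzyl 4,6-bis(benzyloxy)-3-[(6-hydroxy-1-oxo-3-pentyl-1H-isochromen-8-yl)oxy]-2-[(2-pentyl-1,3-dioxolan-2-yl)methyl]benzoate | CCCCCc1cc2cc(O)cc(Oc3c(CC4(CCCCC)OCCO4)c(C(=O)OCc4ccccc4)c(OCc4ccccc4)cc3OCc3ccccc3)c2c(=O)o1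
A6 | alternative 3 | benzyl 4,6-bis(benzyloxy)-3-{[6-(2,4-dioxononyl)-2-oxo-2H-pyran-4-yl]oxy}-2-[(2-pentyl-1,3-dioxolan-2-yl)methyl]benzoate | CCCCCC(=O)CC(=O)Cc1cc(Oc2c(CC3(CCCCC)OCCO3)c(C(=O)OCc3ccccc3)c(OCc3ccccc3)cc2OCc2ccccc2)cc(=O)o1
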